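**Retrosynthetic overview**
- Last bond: the C(sp3)–C(sp2) bond between the CH(CH3) carbon on the central pyranone and the trisubstituted alkene, made by an enantioconvergent Ni-catalysed coupling of an alkenyl bromide (left half, both esters in place) with a 1-chloroethyl pyranone (right half, free alcohol).
- Both pyranone–CH(CH3)–CH(O) units come from vinylogous Mukaiyama aldols of one silyl trienol ether, made by desymmetrising dearomatisation of 2,6-diethyl-3,5-dimethyl-4-pyranone (used twice).
- The left-half aldehyde comes from anti-crotylboration of (E)-3-bromo-2-methylacrolein (from methacrolein), acetylation and ozonolysis.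
- No ring is formed: both pyranone rings are bought intact; ring B (central) is functionalised on both ethyl groups, ring A (terminal) on one.

Assumption: the pyranone, propanal, methacrolein and the (E)-crotylboronate are bought (the pyranone is otherwise one operation from pentan-3-one and propanoic acid in polyphosphoric acid). The sense of induction of the chiral catalysts in steps 2, 5 and 10 is recalled from the closest known substrates and has not been established for these ones; it is checked on the first run and the antipodal catalyst is used if it is reversed.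

**Step 1**
Reactants: 1 2,6-diethyl-3,5-dimethyl-4H-pyran-4-one
Product: 2 tert-butyl{[(2Z)-6-ethyl-2-ethylidene-3,5-dimethyl-2H-pyran-4-yl]oxy}dimethylsilane
Conditions: TBSOTf (1.1 eq), Et3N (1.5 eq), CH2Cl2, 0 °C to rt; pentane extraction, used fresh
Reagents that add atoms: tert-butyldimethylsilyl triflate, CC(C)(C)[Si](C)(C)OS(=O)(=O)C(F)(F)F
Why: Soft enolisation: O-silylation gives a 4-silyloxypyrylium ion whose ethyl CH2 is removed by Et3N, so the pyranone loses both its aromaticity and its symmetry (the two ethyl groups are now different), and the exocyclic methyl lies on the ring-oxygen side (Z) to avoid A(1,3) strain with the 3-methyl group.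

**Step 2**
Reactants: 2 the silyl trienol ether; 3 propanal
Product: 5 2-ethyl-6-[(2S,3S)-3-hydroxypentan-2-yl]-3,5-dimethyl-4H-pyran-4-one, via trichlorosilyl ether 4 (not isolated)
Conditions: SiCl4 (1.2 eq), (R,R)-bisphosphoramide of Denmark (binaphthyldiamine-derived, pentamethylene-linked, 5 mol%), iPr2NEt (0.2 eq), CH2Cl2, −78 °C, 24 h; aq. KF/NaHCO3
Reagents that add atoms: none
Why: Proposed new method: a Lewis-base-activated SiCl4 vinylogous Mukaiyama aldol in which the chiral trichlorosilyl cation binds propanal and exposes its Re face, and the exocyclic carbon of 2 attacks through an open transition state where the aldehyde ethyl group avoids the 3-methyl group of the ring, giving the anti (2S,3S) adduct and restoring the pyranone; the closest known reaction is the same catalyst with γ-methyl ester-derived and dioxinone-derived silyl dienol ethers, which give anti adducts in high ee.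

**Step 3**
Reactants: 5 the hydroxy pyranone
Product: 7 2-[(1RS)-1-chloroethyl]-6-[(2S,3S)-3-hydroxypentan-2-yl]-3,5-dimethyl-4H-pyran-4-one (about 1:1 at the CHCl carbon), via dilithium alkoxide dienolate 6 (not isolated)
Conditions: LiN(iPr)2 (2.2 eq), THF, −78 °C, 45 min; C2Cl6 (1.2 eq), −78 °C; H2O
Reagents that add atoms: hexachloroethane, ClC(Cl)(Cl)C(Cl)(Cl)Cl
Why: Lateral (vinylogous) lithiation followed by electrophilic chlorination: the first equivalent of base makes the alkoxide, which blocks deprotonation of the adjacent C–H, the second removes a proton from the remaining ethyl CH2, and chlorination occurs at the exocyclic carbon because that restores the pyranone; the new centre is unselective, which does not matter because step 10 is stereoconvergent.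

**Step 4**
Reactants: 8 methacrolein (2-methylprop-2-enal)
Product: 10 (2E)-3-bromo-2-methylprop-2-enal, via 2,3-dibromo-2-methylpropanal 9 (not isolated)
Conditions: Br2 (1.0 eq), CH2Cl2, −78 to 0 °C; Et3N (1.2 eq), 0 °C to rt
Reagents that add atoms: bromine, BrBr
Why: Alkene bromination followed by E2 dehydrobromination (the acidic C3–H next to bromine is lost together with the tertiary bromide), and the conjugated E isomer (Br trans to CHO) is the thermodynamic product.

**Step 5**
Reactants: 10 the bromoenal; 11 (E)-crotylboronic acid pinacol ester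
Product: 13 (1E,3R,4R)-1-bromo-2,4-dimethylhexa-1,5-dien-3-ol, via pinacol borate ester 12 (not isolated)
Conditions: (R)-TRIP phosphoric acid (5 mol%), 4 Å MS, toluene, −30 °C; aq. NaHCO3
Reagents that add atoms: none
Why: Chiral phosphoric acid-catalysed crotylboration (Antilla type) through a chair Zimmerman–Traxler transition state, in which the (E)-crotyl geometry gives the anti relationship and the catalyst directs attack on the Re face of the aldehyde to give 3R,4R.

**Step 6**
Reactants: 13 the homoallylic alcohol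
Product: 14 (1E,3R,4R)-1-bromo-2,4-dimethylhexa-1,5-dien-3-yl acetate
Conditions: Ac2O (1.5 eq), pyridine, DMAP (5 mol%), CH2Cl2, 0 °C to rt
Reagents that add atoms: acetic anhydride, CC(=O)OC(C)=O
Why: DMAP-catalysed acylation that touches no stereocentre and installs the acetate of the target at the outset.

**Step 7**
Reactants: 14 the dienyl acetate
Product: 16 (2S,3R,4E)-5-bromo-2,4-dimethyl-1-oxopent-4-en-3-yl acetate, via 1,2,4-trioxolane ozonide 15 (not isolated)
Conditions: O3, CH2Cl2, −78 °C (Sudan red end-point); PPh3 (1.2 eq), −78 °C to rt; used crude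
Reagents that add atoms: ozone, [O-][O+]=O
Why: Ozonolysis with reductive work-up, in which the monosubstituted alkene reacts far faster than the electron-poor trisubstituted bromoalkene and the neutral work-up avoids loss of acetic acid and epimerisation at C2 (the descriptor at C2 changes from R to S only because CHO outranks the neighbouring carbon).

**Step 8**
Reactants: 16 the β-acetoxy aldehyde; 2 the silyl trienol ether (1.5 eq)
Product: 18 (1E,3R,4R,5R,6R)-1-bromo-6-(6-ethyl-3,5-dimethyl-4-oxo-4H-pyran-2-yl)-5-hydroxy-2,4-dimethylhept-1-en-3-yl acetate, via difluoroboryl aldolate 17 (not isolated)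
Conditions: BF3·OEt2 (1.2 eq), CH2Cl2, −78 °C; pH 7 buffer
Reagents that add atoms: none
Why: Vinylogous Mukaiyama aldol through an open transition state, in which Felkin–Anh attack and Evans 1,3-anti induction from the β-acetoxy group reinforce each other for this anti α-methyl-β-acyloxy aldehyde and set C5, while the aldehyde chain avoiding the ring 3-methyl group gives the 5,6-anti relationship and sets C6.

**Step 9**
Reactants: 18 the hydroxy acetate
Product: 19 (1E,3R,4R,5R,6R)-3-(acetyloxy)-1-bromo-6-(6-ethyl-3,5-dimethyl-4-oxo-4H-pyran-2-yl)-2,4-dimethylhept-1-en-5-yl propanoate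
Conditions: (EtCO)2O (3 eq), pyridine, DMAP (0.2 eq), CH2Cl2, 0 °C
Reagents that add atoms: propanoic anhydride, CCC(=O)OC(=O)CC
Why: DMAP-catalysed acylation of the hindered secondary alcohol, run cold and with excess anhydride so that acylation outpaces 1,3-acetyl migration.

**Step 10**
Reactants: 19 the alkenyl bromide; 7 the 1-chloroethyl pyranone
Product: 20 (2R,3R,4R,5R,6E,8S)-5-(acetyloxy)-2-(6-ethyl-3,5-dimethyl-4-oxo-4H-pyran-2-yl)-8-{6-[(2S,3S)-3-hydroxypentan-2-yl]-3,5-dimethyl-4-oxo-4H-pyran-2-yl}-4,6-dimethylnon-6-en-3-yl propanoate (CNP0331774.1)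
Conditions: NiCl2(dme) (10 mol%), (3aR,3a′R,8aS,8a′S)-2,2′-(cyclopropane-1,1-diyl)bis(3a,8a-dihydro-8H-indeno[1,2-d]oxazole) (11 mol%), Mn powder (3 eq), NaI (0.5 eq), DMA, 0 °C to rt
Reagents that add atoms: none
Why: Proposed new method: a Ni-catalysed enantioconvergent reductive cross-electrophile coupling in which the alkenyl–nickel species from 19 (alkene geometry retained) captures the pyranone-stabilised secondary radical formed from either epimer of 7, and the chiral bis(oxazoline)–nickel complex fixes the new centre as S on reductive elimination; the closest known reaction is the asymmetric reductive coupling of alkenyl bromides with 1-arylethyl chlorides (Reisman type) and of α-chloro esters and nitriles.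

**Compound list**
1 | 2,6-diethyl-3,5-dimethyl-4H-pyran-4-one | CCc1oc(CC)c(C)c(=O)c1C | starting material
2 | tert-butyl{[(2Z)-6-ethyl-2-ethylidene-3,5-dimethyl-2H-pyran-4-yl]oxy}dimethylsilane | C/C=C1\OC(CC)=C(C)C(O[Si](C)(C)C(C)(C)C)=C1C | intermediate
3 | propanal | CCC=O | starting material
4 | 2-ethyl-3,5-dimethyl-6-{(2S,3S)-3-[(trichlorosilyl)oxy]pentan-2-yl}-4H-pyran-4-one | CCc1oc([C@@H](C)[C@@H](O[Si](Cl)(Cl)Cl)CC)c(C)c(=O)c1C | intermediate (not isolated)
5 | 2-ethyl-6-[(2S,3S)-3-hydroxypentan-2-yl]-3,5-dimethyl-4H-pyran-4-one | CCc1oc([C@@H](C)[C@@H](O)CC)c(C)c(=O)c1C | intermediate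
6 | dilithium (2Z)-2-ethylidene-3,5-dimethyl-6-[(2S,3S)-3-oxidopentan-2-yl]-2H-pyran-4-olate | C/C=C1\OC([C@@H](C)[C@@H]([O-])CC)=C(C)C([O-])=C1C.[Li+].[Li+] | intermediate (not isolated)
7 | 2-[(1RS)-1-chloroethyl]-6-[(2S,3S)-3-hydroxypentan-2-yl]-3,5-dimethyl-4H-pyran-4-one (both epimers at CHCl) | CC(Cl)c1oc([C@@H](C)[C@@H](O)CC)c(C)c(=O)c1C | intermediate
8 | methacrolein | CC(=C)C=O | starting material
9 | 2,3-dibromo-2-methylpropanal (racemic) | CC(Br)(CBr)C=O | intermediate (not isolated)
10 | (2E)-3-bromo-2-methylprop-2-enal | O=C/C(C)=C/Br | intermediate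
11 | 2-[(2E)-but-2-en-1-yl]-4,4,5,5-tetramethyl-1,3,2-dioxaborolane | C/C=C/CB1OC(C)(C)C(C)(C)O1 | starting material
12 | 2-{[(1E,3R,4R)-1-bromo-2,4-dimethylhexa-1,5-dien-3-yl]oxy}-4,4,5,5-tetramethyl-1,3,2-dioxaborolane | C=C[C@@H](C)[C@@H](OB1OC(C)(C)C(C)(C)O1)/C(C)=C/Br | intermediate (not isolated)
13 | (1E,3R,4R)-1-bromo-2,4-dimethylhexa-1,5-dien-3-ol | C=C[C@@H](C)[C@@H](O)/C(C)=C/Br | intermediate
14 | (1E,3R,4R)-1-bromo-2,4-dimethylhexa-1,5-dien-3-yl acetate | C=C[C@@H](C)[C@@H](OC(C)=O)/C(C)=C/Br | intermediate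
15 | (1E,3R,4S)-1-bromo-2-methyl-4-(1,2,4-trioxolan-3-yl)pent-1-en-3-yl acetate (both epimers at the trioxolane carbon) | C1(OCOO1)[C@@H](C)[C@@H](OC(C)=O)/C(C)=C/Br | intermediate (not isolated)
16 | (2S,3R,4E)-5-bromo-2,4-dimethyl-1-oxopent-4-en-3-yl acetate | O=C[C@@H](C)[C@@H](OC(C)=O)/C(C)=C/Br | intermediate
17 | O-difluoroboryl derivative of 18 | FB(F)O[C@H]([C@@H](C)[C@@H](OC(C)=O)/C(C)=C/Br)[C@@H](C)c1oc(CC)c(C)c(=O)c1C | intermediate (not isolated)
18 | (1E,3R,4R,5R,6R)-1-bromo-6-(6-ethyl-3,5-dimethyl-4-oxo-4H-pyran-2-yl)-5-hydroxy-2,4-dimethylhept-1-en-3-yl acetate | O[C@H]([C@@H](C)[C@@H](OC(C)=O)/C(C)=C/Br)[C@@H](C)c1oc(CC)c(C)c(=O)c1C | intermediate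
19 | (1E,3R,4R,5R,6R)-3-(acetyloxy)-1-bromo-6-(6-ethyl-3,5-dimethyl-4-oxo-4H-pyran-2-yl)-2,4-dimethylhept-1-en-5-yl propanoate | CCC(=O)O[C@H]([C@@H](C)[C@@H](OC(C)=O)/C(C)=C/Br)[C@@H](C)c1oc(CC)c(C)c(=O)c1C | intermediate
20 | (2R,3R,4R,5R,6E,8S)-5-(acetyloxy)-2-(6-ethyl-3,5-dimethyl-4-oxo-4H-pyran-2-yl)-8-{6-[(2S,3S)-3-hydroxypentan-2-yl]-3,5-dimethyl-4-oxo-4H-pyran-2-yl}-4,6-dimethylnon-6-en-3-yl propanoate | CCC(=O)O[C@H]([C@@H](C)[C@@H](OC(C)=O)/C(C)=C/[C@H](C)c1oc([C@@H](C)[C@@H](O)CC)c(C)c(=O)c1C)[C@@H](C)c1oc(CC)c(C)c(=O)c1C | target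

**Step count**
Total: 10 steps. Longest linear sequence: 7 steps (8 → 10 → 13 → 14 → 16 → 18 → 19 → 20).

**The three steps most likely to fail**

Step 10 is the most exposed. The chiral nickel catalyst has to override two complex partners, the allylic acetate of 19 could ionise at low-valent nickel, and the free hydroxyl of 7 could protonate a nickel dienolate. The fallback sets out from 7 (and uses 19) and comes back at 20. Compound 7 is dehydrochlorinated with DBU (toluene, 60 °C) to 2-ethenyl-6-[(2S,3S)-3-hydroxypentan-2-yl]-3,5-dimethyl-4H-pyran-4-one F1. F1 and 19 are then joined by a dual copper hydride/palladium enantioselective Markovnikov hydroalkenylation (Cu(OAc)2, DTBM-SEGPHOS, Pd(OAc)2 with a biaryl phosphine, (MeO)2MeSiH, NaOSiMe3, THF; fluoride work-up frees the hydroxyl that the silane caps in the flask). The ligated CuH adds across the vinyl group to give a pyranone-stabilised secondary alkylcopper of ligand-set configuration, which transmetallates to the alkenylpalladium bromide from 19 and reductively eliminates to 20. The centre is then set by polar hydrocupration and not by radical capture at nickel.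

Step 2 may give low conversion (aliphatic aldehydes are sluggish with this catalyst) or an unexpected sense or level of induction with the new trienol ether. The fallback sets out from 1 and comes back at 5. Compound 1 is deprotonated (LiN(iPr)2, THF, −78 °C) and acylated with N-methoxy-N-methylpropanamide to racemic 2-ethyl-3,5-dimethyl-6-(3-oxopentan-2-yl)-4H-pyran-4-one F2. Reduction with catecholborane and the (R)-methyl-CBS oxazaborolidine (toluene, −78 °C) sets the carbinol centre as S in both antipodes of the ketone. This gives 5 together with its epimer 2-ethyl-6-[(2R,3S)-3-hydroxypentan-2-yl]-3,5-dimethyl-4H-pyran-4-one F3, which is removed by chromatography and returned to F2 by Dess–Martin oxidation. The carbinol centre is set by reagent control and the methyl-bearing centre by separation and recycling, so at most about half of the material comes through per pass.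

Step 8 may suffer from loss of acetic acid from aldehyde 16, from 1,3-acetyl migration in 18, or from a modest anti/syn ratio. The fallback sets out from 13 and comes back at 19; it moves the acetate to the end and carries a silyl ether through the aldol.
- Compound 13 is silylated (TBSOTf, 2,6-lutidine, CH2Cl2, −78 °C) to tert-butyl{[(1E,3R,4R)-1-bromo-2,4-dimethylhexa-1,5-dien-3-yl]oxy}dimethylsilane F4.
- Ozonolysis (O3, CH2Cl2, −78 °C; PPh3) passes through the ozonide of F4 F5 and gives (2S,3R,4E)-5-bromo-3-{[tert-butyl(dimethyl)silyl]oxy}-2,4-dimethylpent-4-enal F6, which can neither eliminate a carboxylic acid nor transfer an acyl group.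
- The BF3·OEt2-mediated aldol with 2 passes through the difluoroboryl aldolate F7 and gives the 3-O-silyl analogue of 18 F8 under Felkin control; any C6 epimer is removed here.
- Propanoylation as in step 9 gives the 3-O-silyl analogue of 19 F9.
- HF·pyridine (THF, 0 °C) gives the 3-hydroxy 5-propanoate F10, and immediate acetylation (Ac2O, DMAP, pyridine) gives 19.

This costs two extra steps and does not by itself improve the anti/syn ratio.

**Further compounds**
F1 | step 10 | 2-ethenyl-6-[(2S,3S)-3-hydroxypentan-2-yl]-3,5-dimethyl-4H-pyran-4-one | C=Cc1oc([C@@H](C)[C@@H](O)CC)c(C)c(=O)c1C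
F2 | step 2 | 2-ethyl-3,5-dimethyl-6-(3-oxopentan-2-yl)-4H-pyran-4-one (racemic) | CCc1oc(C(C)C(=O)CC)c(C)c(=O)c1C
F3 | step 2 | 2-ethyl-6-[(2R,3S)-3-hydroxypentan-2-yl]-3,5-dimethyl-4H-pyran-4-one | CCc1oc([C@H](C)[C@@H](O)CC)c(C)c(=O)c1C
F4 | step 8 | tert-butyl{[(1E,3R,4R)-1-bromo-2,4-dimethylhexa-1,5-dien-3-yl]oxy}dimethylsilane | C=C[C@@H](C)[C@@H](O[Si](C)(C)C(C)(C)C)/C(C)=C/Br
F5 | step 8 | ozonide of F4 (3-substituted 1,2,4-trioxolane, both epimers at the trioxolane carbon) | C1(OCOO1)[C@@H](C)[C@@H](O[Si](C)(C)C(C)(C)C)/C(C)=C/Br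
F6 | step 8 | (2S,3R,4E)-5-bromo-3-{[tert-butyl(dimethyl)silyl]oxy}-2,4-dimethylpent-4-enal | O=C[C@@H](C)[C@@H](O[Si](C)(C)C(C)(C)C)/C(C)=C/Br
F7 | step 8 | O-difluoroboryl derivative of F8 | FB(F)O[C@H]([C@@H](C)[C@@H](O[Si](C)(C)C(C)(C)C)/C(C)=C/Br)[C@@H](C)c1oc(CC)c(C)c(=O)c1C
F8 | step 8 | 3-O-tert-butyldimethylsilyl analogue of 18 (free 5-hydroxyl) | O[C@H]([C@@H](C)[C@@H](O[Si](C)(C)C(C)(C)C)/C(C)=C/Br)[C@@H](C)c1oc(CC)c(C)c(=O)c1C
F9 | step 8 | 3-O-tert-butyldimethylsilyl analogue of 19 (5-propanoate) | CCC(=O)O[C@H]([C@@H](C)[C@@H](O[Si](C)(C)C(C)(C)C)/C(C)=C/Br)[C@@H](C)c1oc(CC)c(C)c(=O)c1C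
F10 | step 8 | 3-hydroxy 5-propanoate (19 without the acetyl group) | CCC(=O)O[C@H]([C@@H](C)[C@@H](O)/C(C)=C/Br)[C@@H](C)c1oc(CC)c(C)c(=O)c1C
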